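The cyclohexene ring (C1 carries CO2Me, C6 is CH2) is opened at C3–C4 and C5–C6: its C1=C2 alkene flanked by C3 and C6 is a Diels–Alder retron. A catalytic enantioselective [4+2] cycloaddition joins an acyclic 1-acetoxy-3-(methoxycarbonyl)butadiene (C3, C2, C1, C6, with the C3 acetate in place) with an (E)-3-acyloxyacrolein (C4, C5) that already carries the (S)-3-methylpentanoate. One operation forms both bonds and all three ring stereocentres: the E alkene gives the 4,5-trans, the endo formyl group the 3,4-cis relation, the catalyst the absolute sense. The C4 formyl group is then exchanged for oxygen with retention and acylated.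

Key step: step 5

Remark: ring locants C1–C6 of the target are used for all ring compounds; (3S)-3-methylpentanoic acid, (2R)-2-methylbutanoic acid and the sodium salt of malonaldehyde are taken as purchasable.

Step 1
Reactants: 1 (3S)-3-methylpentanoic acid; 2 sodium (1E)-3-oxoprop-1-en-1-olate (sodium salt of malonaldehyde)
Product: 4 (1E)-3-oxoprop-1-en-1-yl (3S)-3-methylpentanoate, via (3S)-3-methylpentanoyl chloride 3 (not isolated)
Conditions: (COCl)2, DMF (cat.), CH2Cl2, 0 °C → rt, evaporate; then 2, THF, 0 °C, non-aqueous work-up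
Reagents that add atoms: none
Why: Acid chloride formation followed by O-acylation of the ambident malonaldehyde enolate at its hard oxygen terminus should give the vinylogous mixed anhydride with the E geometry of the enolate kept, and the β-stereocentre of the acid cannot enolise.

Step 2
Reactants: 5 methyl 2-(triphenylphosphoranylidene)propanoate; 6 2,2-dimethoxyacetaldehyde
Product: 7 methyl (2E)-4,4-dimethoxy-2-methylbut-2-enoate
Conditions: CH2Cl2, rt (6 used as its commercial aqueous solution)
Reagents that add atoms: none
Why: Wittig olefination with a stabilised α-methyl ylide should give the E trisubstituted enoate, a geometry that is in any case erased in step 4.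

Step 3
Reactants: 7 methyl (2E)-4,4-dimethoxy-2-methylbut-2-enoate
Product: 8 methyl (2E)-2-methyl-4-oxobut-2-enoate
Conditions: 1 M HCl (aq), acetone, 0 °C → rt
Reagents that add atoms: water, O
Why: Acid-catalysed acetal hydrolysis should free the conjugated aldehyde while the methyl ester and the alkene are inert to cold dilute acid.

Step 4
Reactants: 8 methyl (2E)-2-methyl-4-oxobut-2-enoate
Product: 9 methyl (3E)-4-(acetyloxy)-2-methylidenebut-3-enoate
Conditions: Ac2O, Et3N, DMAP (cat.), THF, 0 °C → rt; kept cold in solution with BHT and used at once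
Reagents that add atoms: acetic anhydride, CC(=O)OC(C)=O
Why: Dienol acetate formation: γ-deprotonation of the enal at the methyl group (vinylogously activated by the aldehyde) and O-acetylation of the dienolate should give the 1-acetoxydiene, the E enol acetate being the favoured isomer.

Step 5
Reactants: 9 methyl (3E)-4-(acetyloxy)-2-methylidenebut-3-enoate; 4 (1E)-3-oxoprop-1-en-1-yl (3S)-3-methylpentanoate
Product: 10 methyl (3R,4S,5R)-3-(acetyloxy)-4-formyl-5-{[(3S)-3-methylpentanoyl]oxy}cyclohex-1-ene-1-carboxylate
Conditions: (S)-3,3-diphenyl-1-(2-methylphenyl)tetrahydro-1H,3H-pyrrolo[1,2-c][1,3,2]oxazaborole (20 mol %), HNTf2 (18 mol %), CH2Cl2, −78 → −40 °C, 9 added slowly; pH 7 buffer quench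
Reagents that add atoms: none
Why: Concerted, asynchronous normal-electron-demand [4+2] cycloaddition in which the N-protonated oxazaborolidine binds the formyl oxygen of the s-trans enal 4 and the s-cis diene 9 adds to its open face; the closest known reaction type is the oxazaborolidinium-catalysed enantioselective Diels–Alder reaction of α,β-enals with 1-oxygenated butadienes. The six-membered carbocycle is closed by suprafacial [4π+2π] bonding of the diene termini C3 and C6 to the enal carbons C4 (α) and C5 (β) in one transition state. C5 is set trans to C4 by the E geometry of 4 and C3 is set cis to C4 by the endo position of the formyl group. The absolute configuration (4S,5R, hence 3R) is set by the catalyst, whose phenyl group stacked under the enal should leave only the Re face of both enal alkene carbons open to the diene. Regioselectivity is required and is secured by the diene itself, since the 1-acetoxy and the 3-methoxycarbonyl group both place the largest HOMO coefficient on the CH2 terminus, which joins the electrophilic β-carbon of the enal. Chemoselectivity against self-dimerisation of the 2-(methoxycarbonyl)diene is secured by the low temperature, the preferential activation of the aldehyde and the slow addition of 9.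

Step 6
Reactants: 10 methyl (3R,4S,5R)-3-(acetyloxy)-4-formyl-5-{[(3S)-3-methylpentanoyl]oxy}cyclohex-1-ene-1-carboxylate
Product: 12 methyl (3R,4S,5R)-3-(acetyloxy)-4-hydroxy-5-{[(3S)-3-methylpentanoyl]oxy}cyclohex-1-ene-1-carboxylate, via C4 formate 11 (not isolated)
Conditions: mCPBA, Na2HPO4, CH2Cl2, 0 °C → rt; then KHCO3 (cat.), MeOH, −10 °C, short contact
Reagents that add atoms: mCPBA (3-chloroperoxybenzoic acid), OOC(=O)c1cccc(Cl)c1
Why: Baeyer–Villiger oxidation of the α-branched aldehyde, in which the secondary carbon C4 migrates to oxygen with retention, should give the formate, which is far more labile than the acetate and the higher ester and is removed by brief mild methanolysis, while the electron-poor C1=C2 alkene is not epoxidised.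

Step 7
Reactants: 12 methyl (3R,4S,5R)-3-(acetyloxy)-4-hydroxy-5-{[(3S)-3-methylpentanoyl]oxy}cyclohex-1-ene-1-carboxylate; 13 (2R)-2-methylbutanoic acid
Product: 14 methyl (3R,4S,5R)-3-(acetyloxy)-4-{[(2R)-2-methylbutanoyl]oxy}-5-{[(3S)-3-methylpentanoyl]oxy}cyclohex-1-ene-1-carboxylate
Conditions: EDC·HCl, DMAP (0.2 equiv), CH2Cl2, 0 °C → rt
Reagents that add atoms: none
Why: Steglich esterification (carbodiimide activation with nucleophilic catalysis) should acylate the last free hydroxyl without touching a ring stereocentre, the low temperature and substoichiometric DMAP keeping the α-stereocentre of the acid and the position of the neighbouring acetate intact.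

Compound list
1 | (3S)-3-methylpentanoic acid | CC[C@H](C)CC(=O)O | starting material
2 | sodium (1E)-3-oxoprop-1-en-1-olate (sodium salt of malonaldehyde) | [Na+].[O-]/C=C/C=O | starting material
3 | (3S)-3-methylpentanoyl chloride | CC[C@H](C)CC(Cl)=O | intermediate
4 | (1E)-3-oxoprop-1-en-1-yl (3S)-3-methylpentanoate | CC[C@H](C)CC(=O)O/C=C/C=O | intermediate
5 | methyl 2-(triphenylphosphoranylidene)propanoate | COC(=O)C(C)=P(c1ccccc1)(c1ccccc1)c1ccccc1 | starting material
6 | 2,2-dimethoxyacetaldehyde | COC(OC)C=O | starting material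
7 | methyl (2E)-4,4-dimethoxy-2-methylbut-2-enoate | COC(OC)/C=C(\C)C(=O)OC | intermediate
8 | methyl (2E)-2-methyl-4-oxobut-2-enoate | O=C/C=C(\C)C(=O)OC | intermediate
9 | methyl (3E)-4-(acetyloxy)-2-methylidenebut-3-enoate | C=C(C(=O)OC)/C=C/OC(C)=O | intermediate
10 | methyl (3R,4S,5R)-3-(acetyloxy)-4-formyl-5-{[(3S)-3-methylpentanoyl]oxy}cyclohex-1-ene-1-carboxylate | CC[C@H](C)CC(=O)O[C@@H]1CC(C(=O)OC)=C[C@@H](OC(C)=O)[C@H]1C=O | intermediate
11 | methyl (3R,4S,5R)-3-(acetyloxy)-4-(formyloxy)-5-{[(3S)-3-methylpentanoyl]oxy}cyclohex-1-ene-1-carboxylate | CC[C@H](C)CC(=O)O[C@@H]1CC(C(=O)OC)=C[C@@H](OC(C)=O)[C@H]1OC=O | intermediate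
12 | methyl (3R,4S,5R)-3-(acetyloxy)-4-hydroxy-5-{[(3S)-3-methylpentanoyl]oxy}cyclohex-1-ene-1-carboxylate | CC[C@H](C)CC(=O)O[C@@H]1CC(C(=O)OC)=C[C@@H](OC(C)=O)[C@H]1O | intermediate
13 | (2R)-2-methylbutanoic acid | CC[C@@H](C)C(=O)O | starting material
14 | methyl (3R,4S,5R)-3-(acetyloxy)-4-{[(2R)-2-methylbutanoyl]oxy}-5-{[(3S)-3-methylpentanoyl]oxy}cyclohex-1-ene-1-carboxylate | CC[C@H](C)CC(=O)O[C@@H]1CC(C(=O)OC)=C[C@@H](OC(C)=O)[C@H]1OC(=O)[C@H](C)CC | target

Total step count: 7. Longest linear sequence: 6 steps (steps 2 to 7).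

Steps most likely to fail

Step 5. The acetoxy diene is only weakly electron-rich, so self-dimerisation through its acrylate unit may outrun the cross-cycloaddition, and an uncatalysed background reaction may erode facial selectivity. The sense of induction rests on the pre-transition-state model; the mirror-image catalyst is equally accessible. The fallback sets out from 8 and comes back to the route at 14. Silylation of 8 (iPr3SiOTf, Et3N, CH2Cl2, −78 → 0 °C) should give the more electron-rich dienol ether methyl (3E)-2-methylidene-4-[(triisopropylsilyl)oxy]but-3-enoate F1. Its cycloaddition with 4 under the catalyst of step 5 should give methyl (3R,4S,5R)-4-formyl-5-{[(3S)-3-methylpentanoyl]oxy}-3-[(triisopropylsilyl)oxy]cyclohex-1-ene-1-carboxylate F2. Baeyer–Villiger oxidation (mCPBA, Na2HPO4) leads to the C4 formate F3 (not isolated), methanolysed (KHCO3, MeOH) to the C4 alcohol F4. Steglich esterification with 13, now with no vicinal acetate present, gives the silyl ether diester F5. HF·pyridine in THF frees the C3 alcohol F6, which is acetylated at once (Ac2O, pyridine, 0 °C) to 14.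

Step 6. Because C4 carries two β-acyloxy groups its migratory aptitude is lowered, so formyl-hydrogen migration to the carboxylic acid may compete, as may loss of acetate by β-elimination from the aldehyde. The fallback sets out from 10 and comes back at 12. Silylation (tBuMe2SiOTf, Et3N, CH2Cl2, −78 °C) turns the aldehyde into the exocyclic silyl enol ether F7 (either geometry serves). Ozone (CH2Cl2/MeOH, −78 °C) cleaves this electron-rich alkene in preference to the conjugated C1=C2 bond to give the C4 ketone F8, which is reduced in the same flask with NaBH4 at −78 °C. Axial hydride delivery on the face opposite the pseudoaxial C3 acetate should give the equatorial C4 hydroxyl, cis to C3–O and trans to C5–O, that is 12. This path is stereoconvergent at C4.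

Step 7. The C4 hydroxyl lies between two acyloxy groups, so acylation may be slow enough for base-mediated acetyl migration from O3 to O4 and for ketene-type epimerisation of the activated α-branched acid. The fallback sets out from 13 and 12 and comes back at 14. Acid 13 is first converted (DCC, 0.5 equiv, CH2Cl2) into the symmetric anhydride (2R)-2-methylbutanoic anhydride F9. This is transferred to 12 under Lewis acid catalysis (Sc(OTf)3, 5 mol %, MeCN, −20 °C) with no base present, so neither acyl migration nor ketene formation has a pathway.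

Further compounds
F1 | step 5 | methyl (3E)-2-methylidene-4-[(triisopropylsilyl)oxy]but-3-enoate | C=C(C(=O)OC)/C=C/O[Si](C(C)C)(C(C)C)C(C)C
F2 | step 5 | methyl (3R,4S,5R)-4-formyl-5-{[(3S)-3-methylpentanoyl]oxy}-3-[(triisopropylsilyl)oxy]cyclohex-1-ene-1-carboxylate | CC[C@H](C)CC(=O)O[C@@H]1CC(C(=O)OC)=C[C@@H](O[Si](C(C)C)(C(C)C)C(C)C)[C@H]1C=O
F3 | step 5 | methyl (3R,4S,5R)-4-(formyloxy)-5-{[(3S)-3-methylpentanoyl]oxy}-3-[(triisopropylsilyl)oxy]cyclohex-1-ene-1-carboxylate | CC[C@H](C)CC(=O)O[C@@H]1CC(C(=O)OC)=C[C@@H](O[Si](C(C)C)(C(C)C)C(C)C)[C@H]1OC=O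
F4 | step 5 | methyl (3R,4S,5R)-4-hydroxy-5-{[(3S)-3-methylpentanoyl]oxy}-3-[(triisopropylsilyl)oxy]cyclohex-1-ene-1-carboxylate | CC[C@H](C)CC(=O)O[C@@H]1CC(C(=O)OC)=C[C@@H](O[Si](C(C)C)(C(C)C)C(C)C)[C@H]1O
F5 | step 5 | methyl (3R,4S,5R)-4-{[(2R)-2-methylbutanoyl]oxy}-5-{[(3S)-3-methylpentanoyl]oxy}-3-[(triisopropylsilyl)oxy]cyclohex-1-ene-1-carboxylate | CC[C@H](C)CC(=O)O[C@@H]1CC(C(=O)OC)=C[C@@H](O[Si](C(C)C)(C(C)C)C(C)C)[C@H]1OC(=O)[C@H](C)CC
F6 | step 5 | methyl (3R,4R,5R)-3-hydroxy-4-{[(2R)-2-methylbutanoyl]oxy}-5-{[(3S)-3-methylpentanoyl]oxy}cyclohex-1-ene-1-carboxylate | CC[C@H](C)CC(=O)O[C@@H]1CC(C(=O)OC)=C[C@@H](O)[C@H]1OC(=O)[C@H](C)CC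
F7 | step 6 | methyl (3R,5R)-3-(acetyloxy)-4-{[(tert-butyldimethylsilyl)oxy]methylidene}-5-{[(3S)-3-methylpentanoyl]oxy}cyclohex-1-ene-1-carboxylate (mixture of alkene isomers) | CC[C@H](C)CC(=O)O[C@@H]1CC(C(=O)OC)=C[C@@H](OC(C)=O)C1=CO[Si](C)(C)C(C)(C)C
F8 | step 6 | methyl (3R,5R)-3-(acetyloxy)-5-{[(3S)-3-methylpentanoyl]oxy}-4-oxocyclohex-1-ene-1-carboxylate | CC[C@H](C)CC(=O)O[C@@H]1CC(C(=O)OC)=C[C@@H](OC(C)=O)C1=O
F9 | step 7 | (2R)-2-methylbutanoic anhydride | CC[C@@H](C)C(=O)OC(=O)[C@H](C)CC
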